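**Retrosynthetic overview**
- Final operations: desilylation and a reagent-controlled 1,2-reduction lead back to the ring A ketone.
- Ring A is a cyclohexene whose ring C=C lies between the CMe2 carbon and a ring CH2, with an exocyclic =CH2 on the ring carbon flanked by that CH2 and the side-chain methine. This is the Diels–Alder pattern of 4-methylpenta-1,3-diene added across the carbonyl-conjugated C=C of an allene; the bonds cut are methine–CMe2 and C(=CH2)–CH2.
- The allenyl dienone comes from the ring B E-enal by propargylation and oxidation/isomerisation; the enal comes from a ring B methyl ketone by Horner–Wadsworth–Emmons olefination.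
- Ring B is taken from (S)-limonene: epoxide hydrolysis to the trans-diaxial diol sets the tertiary carbinol, and the C–Br centre comes from SN2 inversion of the secondary carbinol.
- Ring order: ring B from the chiral pool first, ring A closed last by the cycloaddition.

Key step: step 13

Remark on protecting group: the tertiary alcohol is carried as its triethylsilyl ether, which should survive the Lewis-acidic cycloaddition and the many intervening steps better than a smaller silyl group.
Assumption on the cycloaddition catalyst: the face chosen by the oxazaborolidinium salt on an allenyl ketone is assumed to follow the two-point binding known for enones; the (S)-catalyst is the first choice and, if the sense is opposite, its mirror image is used with no other change.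

**Route**

Step 1
Reactants: 1 (S)-(−)-limonene
Product: 2 (4S)-limonene 1,2-oxide (mixture of the two epoxide epimers)
Conditions: mCPBA (1.0 equiv), NaHCO3, CH2Cl2, 0 °C
Reagents that add atoms: 3-chloroperoxybenzoic acid, O=C(OO)c1cccc(Cl)c1
Why: Prilezhaev epoxidation is fastest at the electron-rich trisubstituted ring alkene, so one equivalent of peracid should spare the isopropenyl group; both epoxide epimers are carried on because the next step converges them, and the C4 stereocentre comes from the terpene.

Step 2
Reactants: 2 (4S)-limonene 1,2-oxide
Product: 3 (1R,2R,4S)-limonene-1,2-diol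
Conditions: H2SO4 (1% aq), THF, 0 °C → rt; crystallisation
Reagents that add atoms: water, O
Why: Acid-catalysed epoxide hydrolysis under the Fürst–Plattner rule (trans-diaxial opening) should funnel both epoxides to the same diol, water entering at C1 of one epimer and at C2 of the other; this sets the tertiary carbinol (OH cis to the isopropenyl group) and leaves an axial secondary OH of the configuration needed for later inversion.

Step 3
Reactants: 3 (1R,2R,4S)-limonene-1,2-diol
Product: 4 secondary mono-acetate of the diol
Conditions: Ac2O, pyridine, DMAP (cat.), CH2Cl2, 0 °C → rt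
Reagents that add atoms: acetic anhydride, CC(=O)OC(C)=O
Why: Nucleophile-catalysed acylation distinguishes cleanly between the secondary and the tertiary hydroxyl, so only the secondary oxygen is blocked.

Step 4
Reactants: 4 secondary mono-acetate
Product: 5 acetate with the tertiary oxygen as triethylsilyl ether
Conditions: Et3SiOTf, 2,6-lutidine, CH2Cl2, −78 → 0 °C
Reagents that add atoms: triethylsilyl trifluoromethanesulfonate, CC[Si](CC)(CC)OS(=O)(=O)C(F)(F)F
Why: A silyl triflate with a hindered pyridine base is the standard silylation of a tertiary alcohol, and the acetate keeps the secondary oxygen out of play.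

Step 5
Reactants: 5 acetate triethylsilyl ether
Product: 6 secondary alcohol with tertiary triethylsilyl ether
Conditions: i-Bu2AlH, CH2Cl2, −78 °C; aq. KNaC4H4O6
Reagents that add atoms: none
Why: Reductive ester cleavage with i-Bu2AlH at low temperature frees the secondary alcohol under non-basic conditions, which avoids 1,2-silyl migration to the neighbouring oxygen.

Step 6
Reactants: 6 secondary alcohol with tertiary triethylsilyl ether
Product: 8 (1R,2S,4S)-2-bromo-1-methyl-4-(prop-1-en-2-yl)cyclohexyl triethylsilyl ether, via axial secondary triflate 7 (not isolated)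
Conditions: Tf2O (1.1 equiv), 2,6-lutidine, CH2Cl2, −40 °C; then Bu4NBr, toluene, −40 °C → rt
Reagents that add atoms: tetrabutylammonium bromide, CCCC[N+](CCCC)(CCCC)CCCC.[Br-]; trifluoromethanesulfonic anhydride (its atoms stay only in intermediate 7), O=S(=O)(OS(=O)(=O)C(F)(F)F)C(F)(F)F
Why: SN2 displacement of the axial secondary triflate by bromide (Walden inversion) should place bromine equatorial and cis to the tertiary silyloxy group, which sets the C–Br stereocentre; the hindered, weakly nucleophilic silyl ether limits oxiranium participation and bromide is too weak a base for much E2.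

Step 7
Reactants: 8 bromo silyl ether
Product: 10 ring B methyl ketone, via secondary ozonide 9 (not isolated)
Conditions: O3, CH2Cl2, −78 °C; then PPh3, −78 °C → rt
Reagents that add atoms: ozone, [O-][O+]=O
Why: Ozonolysis with reductive work-up cleaves the only alkene, the isopropenyl group, to the methyl ketone without touching the bromide or the silyl ether.

Step 8
Reactants: 10 ring B methyl ketone; 11 triethyl phosphonoacetate
Product: 12 ring B E-enoate
Conditions: NaH (slightly less than the phosphonate), THF, 0 → 50 °C; chromatography to remove the minor Z isomer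
Reagents that add atoms: none
Why: Horner–Wadsworth–Emmons olefination of the methyl ketone should favour the E-enoate (ester trans to the cyclohexyl group); the ring carbon α to the ketone keeps its configuration because the equatorial arrangement is the thermodynamic one, and the weakly basic phosphonate anion should not eliminate or cyclise the hindered bromide.

Step 9
Reactants: 12 ring B E-enoate
Product: 13 ring B E-allylic alcohol
Conditions: i-Bu2AlH, CH2Cl2, −78 °C; aq. KNaC4H4O6
Reagents that add atoms: none
Why: 1,2-Reduction of the α,β-unsaturated ester by i-Bu2AlH gives the allylic alcohol without affecting the alkene geometry, the bromide or the silyl ether.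

Step 10
Reactants: 13 ring B E-allylic alcohol
Product: 14 ring B E-enal
Conditions: MnO2, CH2Cl2, rt
Reagents that add atoms: none
Why: MnO2 oxidises allylic alcohols selectively to enals under neutral conditions with retention of the E geometry.

Step 11
Reactants: 14 ring B E-enal; 15 3-bromoprop-1-yne
Product: 16 homopropargylic alcohol (both carbinol epimers)
Conditions: Zn dust, THF, 0 °C → rt; aq. NH4Cl
Reagents that add atoms: none
Why: Barbier-type propargylation, in which allenylzinc bromide formed in the flask adds 1,2 to the enal through a cyclic SE2' transition state to give the homopropargylic alcohol; the carbinol configuration is irrelevant because it is oxidised next.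

Step 12
Reactants: 16 homopropargylic alcohol
Product: 18 ring B allenyl dienone, via β,γ-alkynyl ketone 17 (not isolated)
Conditions: Dess–Martin periodinane, CH2Cl2, 0 °C → rt; then Et3N (cat.), 0 °C; used at once
Reagents that add atoms: none
Why: Dess–Martin oxidation gives the β,γ-alkynyl ketone, whose CH2 between carbonyl and alkyne is acidic enough for an amine-mediated prototropic shift to the conjugated allenyl ketone, the usual entry to allenyl vinyl ketones.

Step 13
Reactants: 18 ring B allenyl dienone; 19 4-methylpenta-1,3-diene
Product: 20 ring A ketone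
Conditions: (S)-B-(o-tolyl)-α,α-diphenylprolinol oxazaborolidine (20 mol %), HNTf2 (18 mol %), 19 (5 equiv), CH2Cl2, −78 → −40 °C; pH 7 buffer at −78 °C
Reagents that add atoms: none
Why: Proposed new method: the N-protonated oxazaborolidine should bind the ketone oxygen on the allene side (the lone pair on the enone side is blocked by the β-methyl group cis to the carbonyl of the s-cis enone arm) and lower the LUMO of the conjugated allene C=C, so that a concerted but asynchronous normal-demand [4+2] cycloaddition takes place in which the CH2 terminus of the diene bonds first to the central allene carbon and the CMe2 terminus then bonds to the carbon α to the ketone; the closest known reactions are the AlCl3- or EtAlCl2-promoted Diels–Alder additions of allenyl ketones and allenoates to 1,3-dienes and the oxazaborolidinium-catalysed enantioselective Diels–Alder reactions of enones. Ring A closes by intermolecular [4+2] cycloaddition (two σ-bonds, six-membered carbocycle), and the distal allene π-bond is left as the exocyclic methylene. The only new stereocentre, the ring A methine, has no useful substrate bias because the ring B centres are remote, so it is set by the chiral catalyst, which shields one face of the allene α,β-bond. The step needs regioselectivity, secured by the polarised dienophile (electrophilic central carbon) and the more nucleophilic unsubstituted diene terminus, and site selectivity for the allene over the enone C=C, secured by the β,β-disubstitution of the latter. Nazarov-type 4π-closure of the activated allenyl vinyl ketone is the main competitor and should be slowed by the absence of α-substituents, the fully substituted β-terminus, the low temperature and the excess of diene. The β,γ-unsaturated ketone is quenched cold into neutral buffer so that the methine does not epimerise and the methylene does not move into conjugation.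

Step 14
Reactants: 20 ring A ketone
Product: 21 (R)-allylic alcohol, tertiary triethylsilyl ether
Conditions: (R)-2-methyl-CBS-oxazaborolidine (30 mol %), catecholborane, toluene, −78 → −40 °C; MeOH, aqueous work-up
Reagents that add atoms: none
Why: Corey–Bakshi–Shibata reduction, in which the enone arm is held s-cis by its β-methyl group and blocks the oxygen lone pair on that side, so the catalyst boron should bind on the ring A side (alkenyl as the large group) and the (R)-catalyst should deliver hydride to the face remote from the CMe2 group to give the (R)-carbinol, the epimer opposite to the Felkin–Anh prediction for the free ketone; the reduction is 1,2-selective and base-free, so the α-methine is kept, and catecholborane at low temperature should not hydroborate the alkenes.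

Step 15
Reactants: 21 (R)-allylic alcohol, tertiary triethylsilyl ether
Product: 22 target
Conditions: HF·pyridine, pyridine, THF, 0 °C → rt
Reagents that add atoms: none
Why: Fluoride-mediated cleavage of the tertiary triethylsilyl ether under pyridine-buffered conditions frees the tertiary alcohol without ionising the allylic alcohol, and the syn bromohydrin cannot close to an epoxide.

**Compound list**
1 | (S)-(−)-limonene, (4S)-1-methyl-4-(prop-1-en-2-yl)cyclohex-1-ene | C=C(C)[C@H]1CCC(C)=CC1 | starting material
2 | (4S)-limonene 1,2-oxide, mixture of epoxide epimers | C=C(C)[C@H]1CCC2(C)OC2C1 | intermediate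
3 | (1R,2R,4S)-1-methyl-4-(prop-1-en-2-yl)cyclohexane-1,2-diol | C=C(C)[C@H]1CC[C@@](C)(O)[C@H](O)C1 | intermediate
4 | (1R,2R,5S)-2-hydroxy-2-methyl-5-(prop-1-en-2-yl)cyclohexyl acetate | C=C(C)[C@H]1CC[C@@](C)(O)[C@H](OC(C)=O)C1 | intermediate
5 | (1R,2R,5S)-2-methyl-5-(prop-1-en-2-yl)-2-[(triethylsilyl)oxy]cyclohexyl acetate | C=C(C)[C@H]1CC[C@@](C)(O[Si](CC)(CC)CC)[C@H](OC(C)=O)C1 | intermediate
6 | (1R,2R,5S)-2-methyl-5-(prop-1-en-2-yl)-2-[(triethylsilyl)oxy]cyclohexan-1-ol | C=C(C)[C@H]1CC[C@@](C)(O[Si](CC)(CC)CC)[C@H](O)C1 | intermediate
7 | (1R,2R,5S)-2-methyl-5-(prop-1-en-2-yl)-2-[(triethylsilyl)oxy]cyclohexyl trifluoromethanesulfonate | C=C(C)[C@H]1CC[C@@](C)(O[Si](CC)(CC)CC)[C@H](OS(=O)(=O)C(F)(F)F)C1 | intermediate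
8 | {[(1R,2S,4S)-2-bromo-1-methyl-4-(prop-1-en-2-yl)cyclohexyl]oxy}triethylsilane | C=C(C)[C@H]1CC[C@@](C)(O[Si](CC)(CC)CC)[C@@H](Br)C1 | intermediate
9 | secondary ozonide of 8, 3-methyl-3-{(1S,3S,4R)-3-bromo-4-methyl-4-[(triethylsilyl)oxy]cyclohexyl}-1,2,4-trioxolane | CC1(OOCO1)[C@H]2CC[C@@](C)(O[Si](CC)(CC)CC)[C@@H](Br)C2 | intermediate
10 | 1-{(1S,3S,4R)-3-bromo-4-methyl-4-[(triethylsilyl)oxy]cyclohexyl}ethan-1-one | CC(=O)[C@H]1CC[C@@](C)(O[Si](CC)(CC)CC)[C@@H](Br)C1 | intermediate
11 | triethyl phosphonoacetate | CCOC(=O)CP(=O)(OCC)OCC | starting material
12 | ethyl (2E)-3-{(1S,3S,4R)-3-bromo-4-methyl-4-[(triethylsilyl)oxy]cyclohexyl}but-2-enoate | CCOC(=O)/C=C(\C)[C@H]1CC[C@@](C)(O[Si](CC)(CC)CC)[C@@H](Br)C1 | intermediate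
13 | (2E)-3-{(1S,3S,4R)-3-bromo-4-methyl-4-[(triethylsilyl)oxy]cyclohexyl}but-2-en-1-ol | OC/C=C(\C)[C@H]1CC[C@@](C)(O[Si](CC)(CC)CC)[C@@H](Br)C1 | intermediate
14 | (2E)-3-{(1S,3S,4R)-3-bromo-4-methyl-4-[(triethylsilyl)oxy]cyclohexyl}but-2-enal | O=C/C=C(\C)[C@H]1CC[C@@](C)(O[Si](CC)(CC)CC)[C@@H](Br)C1 | intermediate
15 | 3-bromoprop-1-yne | C#CCBr | starting material
16 | (5E)-6-{(1S,3S,4R)-3-bromo-4-methyl-4-[(triethylsilyl)oxy]cyclohexyl}hept-5-en-1-yn-4-ol, both C4 epimers | C#CCC(O)/C=C(\C)[C@H]1CC[C@@](C)(O[Si](CC)(CC)CC)[C@@H](Br)C1 | intermediate
17 | (5E)-6-{(1S,3S,4R)-3-bromo-4-methyl-4-[(triethylsilyl)oxy]cyclohexyl}hept-5-en-1-yn-4-one | C#CCC(=O)/C=C(\C)[C@H]1CC[C@@](C)(O[Si](CC)(CC)CC)[C@@H](Br)C1 | intermediate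
18 | (5E)-6-{(1S,3S,4R)-3-bromo-4-methyl-4-[(triethylsilyl)oxy]cyclohexyl}hepta-1,2,5-trien-4-one | C=C=CC(=O)/C=C(\C)[C@H]1CC[C@@](C)(O[Si](CC)(CC)CC)[C@@H](Br)C1 | intermediate
19 | 4-methylpenta-1,3-diene | CC(C)=CC=C | starting material
20 | (2E)-3-{(1S,3S,4R)-3-bromo-4-methyl-4-[(triethylsilyl)oxy]cyclohexyl}-1-[(1R)-2,2-dimethyl-6-methylidenecyclohex-3-en-1-yl]but-2-en-1-one | C=C1CC=CC(C)(C)[C@@H]1C(=O)/C=C(\C)[C@H]1CC[C@@](C)(O[Si](CC)(CC)CC)[C@@H](Br)C1 | intermediate
21 | (1R,2E)-3-{(1S,3S,4R)-3-bromo-4-methyl-4-[(triethylsilyl)oxy]cyclohexyl}-1-[(1R)-2,2-dimethyl-6-methylidenecyclohex-3-en-1-yl]but-2-en-1-ol | C=C1CC=CC(C)(C)[C@@H]1[C@H](O)/C=C(\C)[C@H]1CC[C@@](C)(O[Si](CC)(CC)CC)[C@@H](Br)C1 | intermediate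
22 | (1R,2S,4S)-2-bromo-4-{(2E,4R)-4-[(1R)-2,2-dimethyl-6-methylidenecyclohex-3-en-1-yl]-4-hydroxybut-2-en-2-yl}-1-methylcyclohexan-1-ol | C=C1CC=CC(C)(C)[C@@H]1[C@H](O)/C=C(\C)[C@H]1CC[C@@](C)(O)[C@@H](Br)C1 | target

**Step count**
Total: 15 steps. Longest linear sequence: 15 steps (1 → 22); 11, 15 and 19 are bought.

**Steps most likely to fail**

Step 13 (proposed new method). The chiral Brønsted-activated Lewis acid may trigger 4π-electrocyclisation of the dienone or cationic oligomerisation of the diene faster than cycloaddition, or it may discriminate the two allene faces poorly. The fallback gives up catalyst control of the methine and uses only known chemistry. It sets out from 18 and 19, which are combined under the established achiral aluminium Lewis acid activation for allenyl ketone dienophiles (Me2AlCl, CH2Cl2, −78 °C) or, acid-free, under high pressure. This should give 20 together with its ring A methine epimer F1. The mixture is reduced as in step 14, where the catalyst should fix the same carbinol configuration in both, so that 21 is accompanied by the (1'S)-methine carbinol F2. These two differ in the relative configuration of adjacent centres and should separate by chromatography; F2 is discarded and the route is rejoined at 21.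

Step 6. Backside attack next to the fully substituted carbon may be so slow that E2 loss of triflate to the cyclohexene, or participation of the anti-periplanar silyloxy oxygen (epoxide formation or substitution with retention), takes over. The fallback avoids a free sulfonate ester. It sets out from 6, which is treated with CBr4 and PPh3 (toluene, up to 60 °C) so that the oxygen leaves as phosphine oxide from the alkoxytriphenylphosphonium bromide F3. This is a tight ion pair whose collapse delivers bromide with inversion in a neutral medium and without an ionising leaving group. It comes back to the route at 8.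

Step 14. Hydride delivery may show poor face selectivity if the catalyst binds the carbonyl on either side, or if the intrinsic bias of the α-branched ketone opposes it. The fallback turns to substrate control followed by stereoinversion. It sets out from 20, which is reduced under Felkin–Anh control with NaBH4/CeCl3·7H2O (MeOH, −78 °C) to the (S)-carbinol F4. Mitsunobu reaction (4-nitrobenzoic acid, PPh3, DIAD, THF) inverts the carbinol to the (R)-4-nitrobenzoate F5, and methanolysis (K2CO3, MeOH) returns to the route at 21.

**Further compounds**
F1 | step 13 | ring A methine epimer of 20, (1S)-2,2-dimethyl-6-methylidenecyclohex-3-en-1-yl ketone | C=C1CC=CC(C)(C)[C@H]1C(=O)/C=C(\C)[C@H]1CC[C@@](C)(O[Si](CC)(CC)CC)[C@@H](Br)C1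
F2 | step 13 | (1R)-carbinol bearing the (1S)-ring A methine, diastereomer of 21 | C=C1CC=CC(C)(C)[C@H]1[C@H](O)/C=C(\C)[C@H]1CC[C@@](C)(O[Si](CC)(CC)CC)[C@@H](Br)C1
F3 | step 6 | alkoxytriphenylphosphonium bromide of 6 | C=C(C)[C@H]1CC[C@@](C)(O[Si](CC)(CC)CC)[C@H](O[P+](c2ccccc2)(c2ccccc2)c2ccccc2)C1.[Br-]
F4 | step 14 | (1S)-carbinol epimer of 21 | C=C1CC=CC(C)(C)[C@@H]1[C@@H](O)/C=C(\C)[C@H]1CC[C@@](C)(O[Si](CC)(CC)CC)[C@@H](Br)C1
F5 | step 14 | (1R)-4-nitrobenzoate of 21 | C=C1CC=CC(C)(C)[C@@H]1[C@H](OC(=O)c2ccc(cc2)[N+](=O)[O-])/C=C(\C)[C@H]1CC[C@@](C)(O[Si](CC)(CC)CC)[C@@H](Br)C1
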